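C1 and C5 are the bridgeheads. With the aroyl-bearing enol arm C2–C3–C4 and the bridging ketone C9 they form ring A; C6 (CH2), C7 (CH–prenyl) and C8 (carrying CH3 and 4-methylpent-3-enyl, bonded to C1) complete ring B.
Enabling feature: C6–C7–C8 plus the C8 methyl and homoprenyl groups is a geranyl chain on C5. Its 2,3-alkene (C7=C8) has gained a prenyl group at C7 and a bond from C8 to C1, the enol carbon of ring A that lies 1,3 to C5.
Cuts: C7–prenyl and C8–C1 together, which opens ring B to a monocyclic dienone and dimethylallyl diphosphate. Then C5–geranyl, the two ring–prenyl bonds and the ring–aroyl bond, back to phloroglucinol.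
Forward: ring A is the phloroglucinol ring, which is aroylated, C-prenylated twice and dearomatised by C-geranylation. Ring B closes last, in an enzymatic prenylation–cyclisation.
Stereochemistry: C5 is made racemic and the (S) antipode is taken on a chiral phase. C1 follows from C5; C7 and C8 follow from anti addition across the E-alkene in a chair held by the enzyme.
The phenol of the aroyl ring travels as its mesylate from step 1 to step 6.

Key step: step 7

Assumption: a UbiA-type prenyltransferase that accepts the monocyclic precursor and closes onto C1 can be found among homologues of the known bicyclising enzymes in Hypericum, Garcinia or Clusia species that accumulate C3-aroyl bicyclic acylphloroglucinols; the enol tautomers of the dienones and of the target interconvert, and names, SMILES and descriptors refer to the tautomer drawn.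

Step 1
Reactants: 1 3-hydroxybenzoic acid
Product: 2 3-(methylsulfonyloxy)benzoic acid
Conditions: MsCl (1.3 equiv), NaOH (2.5 equiv, aq), THF/H2O, 0 °C to rt; then HCl
Reagents that add atoms: methanesulfonyl chloride, CS(=O)(=O)Cl
Why: Schotten–Baumann sulfonylation of the phenoxide, in which any mixed carboxylic–sulfonic anhydride is hydrolysed back by the aqueous base; the aryl mesylate is chosen because it tolerates AlCl3 and cold dilute alkali yet falls to excess hydroxide at room temperature.

Step 2
Reactants: 2 3-(methylsulfonyloxy)benzoic acid; 3 phloroglucinol (anhydrous)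
Product: 5 3-(2,4,6-trihydroxybenzoyl)phenyl methanesulfonate, via acid chloride 4 (not isolated)
Conditions: SOCl2, cat. DMF, toluene, 70 °C, evaporate; then 3 (1.2 equiv), AlCl3 (4 equiv), PhNO2/CH2Cl2, 0 to 60 °C; ice/HCl
Reagents that add atoms: thionyl chloride, O=S(Cl)Cl (chlorine of 4)
Why: Friedel–Crafts acylation of the very electron-rich phloroglucinol by the aroyl chloride–AlCl3 complex, which stops after one C-acylation because the chelated ketone deactivates the ring, while the aryl mesylate is inert to the Lewis acid.

Step 3
Reactants: 5 3-(2,4,6-trihydroxybenzoyl)phenyl methanesulfonate; 6 prenyl bromide (2.1 equiv)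
Product: 7 3-[2,4,6-trihydroxy-3,5-bis(3-methylbut-2-enyl)benzoyl]phenyl methanesulfonate
Conditions: KOH (2.2 equiv, 1 M aq), 0 °C; then HCl to pH 3
Reagents that add atoms: prenyl bromide (6), CC(C)=CCBr
Why: Twofold C-alkylation of the ambident acylphloroglucinolate in water, the standard route to 3,5-diprenyl acylphloroglucinols: hydrogen bonding shields the oxygens and sends the soft allylic bromide to the two free ring carbons, and the phenolic protons buffer the hydroxide so that the mesylate survives at 0 °C.

Step 4
Reactants: 7 3-[2,4,6-trihydroxy-3,5-bis(3-methylbut-2-enyl)benzoyl]phenyl methanesulfonate; 8 geranyl bromide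
Product: 9 rac-6-[(2E)-3,7-dimethylocta-2,6-dienyl]-3,5-dihydroxy-4-[3-(methylsulfonyloxy)benzoyl]-2,6-bis(3-methylbut-2-enyl)cyclohexa-2,4-dien-1-one (ring carbon 6 is C5 of the target)
Conditions: LiN(SiMe3)2 (2.1 equiv), THF, 0 °C; then 8 (1.1 equiv), 0 °C to rt; 1 M HCl
Reagents that add atoms: geranyl bromide (8), CC(C)=CCC/C(C)=C/CBr
Why: Alkylative dearomatisation (SN2 C-alkylation of the dilithium phenolate): the two prenyl-bearing carbons are equivalent and more nucleophilic than the aroyl-bearing one, tight O–Li pairing disfavours O-alkylation, the E-alkene of 8 is untouched, all amide base is consumed by the three OH groups so the mesyl CH3 is not deprotonated, and C5 arises as a racemate.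

Step 5
Reactants: 9 racemic mesylate-protected dienone
Product: 10 (6S)-6-[(2E)-3,7-dimethylocta-2,6-dienyl]-3,5-dihydroxy-4-[3-(methylsulfonyloxy)benzoyl]-2,6-bis(3-methylbut-2-enyl)cyclohexa-2,4-dien-1-one
Conditions: preparative SFC, amylose tris(3,5-dimethylphenylcarbamate) on silica, CO2/i-PrOH with 0.1% HCO2H, 35 °C
Reagents that add atoms: none
Why: Resolution by chromatography on a polysaccharide chiral stationary phase, routine for racemic dearomatised acylphloroglucinols; the quaternary C5 cannot epimerise, and the (S) antipode is identified by comparing measured with computed ECD curves.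

Step 6
Reactants: 10 (6S)-mesylate-protected dienone
Product: 11 (6S)-6-[(2E)-3,7-dimethylocta-2,6-dienyl]-3,5-dihydroxy-4-(3-hydroxybenzoyl)-2,6-bis(3-methylbut-2-enyl)cyclohexa-2,4-dien-1-one
Conditions: NaOH (2 M aq, 5 equiv), degassed THF, argon, rt to 40 °C; then cold 1 M HCl to pH 3
Reagents that add atoms: none
Why: Hydroxide-induced cleavage of the aryl alkanesulfonate at sulfur (E1cB through sulfene or direct S–O substitution), during which the triketone is protected as its delocalised enolate, the trisubstituted alkenes are inert and C5 has no path to racemise; methanol is left out so that no methyl mesylate can form, and air is excluded because such enolates autoxidise.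

Step 7
Reactants: 11 (6S)-geranyl-prenyl dienone; 12 dimethylallyl diphosphate (used as its commercial triammonium salt)
Product: 13 (1S,5S,7R,8S)-4-hydroxy-3-(3-hydroxybenzoyl)-8-methyl-1,5,7-tris(3-methylbut-2-enyl)-8-(4-methylpent-3-enyl)bicyclo[3.3.1]non-3-ene-2,9-dione (CNP0406274.2)
Conditions: yeast microsomes carrying the recombinant membrane-bound UbiA-type prenyltransferase, 12 (3 equiv), MgCl2 (10 mM), Tris-HCl (50 mM, pH 7.5), DTT (1 mM), DMSO (2% v/v), 30 °C, argon; EtOAc extraction, reversed-phase HPLC
Reagents that add atoms: dimethylallyl diphosphate (12), CC(C)=CCOP(=O)(O)OP(=O)(O)O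
Why: Proposed new method: the diphosphate of 12, bound to the divalent magnesium of MgCl2 in the aspartate-rich pocket, ionises to the dimethylallyl cation, the geranyl alkene of 11 attacks it through its less substituted carbon C7, and the charge growing at tertiary C8 is quenched by C1 of the ring A enolate (11 is a vinylogous acid and is ionised at pH 7.5), so the C7–prenyl and C8–C1 bonds form in one active-site event. The closest known reaction type is the prenyltransferase-triggered prenylation–cyclisation by which plants turn monocyclic polyprenylated acylphloroglucinols into bicyclo[3.3.1]nonanes in hyperforin-type biosynthesis; there the cation is captured by the acyl-bearing carbon, and neither a 3-hydroxybenzoyl substrate, nor capture by the prenyl-bearing carbon, nor preparative use has been shown. Ring B (C1, C8, C7, C6, C5, C9) closes 6-endo-trig through a chair. C1 is fixed by C5, because the tether C6–C7–C8 reaches only the face of ring A on which the geranyl group stands; C7 and C8 are fixed by anti addition of cation and enolate across the E-alkene within that chair, which places the new prenyl group equatorial on C7, the homoprenyl group equatorial and the methyl group axial on C8, that is (1S,7R,8S). The step needs C1 to win over C3 and the enol oxygens, the C7=C8 alkene to win over the C5-prenyl alkene and the remote alkenes, and the chair to win over the boat. The substrate helps through the 1,3 relation of C5 and C1, the lower nucleophilicity and greater crowding of the aroyl-bearing C3 and the Markovnikov bias of the trisubstituted alkene; the rest has to come from the shape of the pocket, which is why homologues are screened and, if needed, evolved.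

Compound list
1 | 3-hydroxybenzoic acid | O=C(O)c1cccc(O)c1 | starting material
2 | 3-(methylsulfonyloxy)benzoic acid | CS(=O)(=O)Oc1cccc(C(=O)O)c1 | intermediate
3 | phloroglucinol | Oc1cc(O)cc(O)c1 | starting material
4 | 3-(methylsulfonyloxy)benzoyl chloride | CS(=O)(=O)Oc1cccc(C(=O)Cl)c1 | intermediate
5 | 3-(2,4,6-trihydroxybenzoyl)phenyl methanesulfonate | CS(=O)(=O)Oc1cccc(C(=O)c2c(O)cc(O)cc2O)c1 | intermediate
6 | prenyl bromide | CC(C)=CCBr | starting material
7 | 3-[2,4,6-trihydroxy-3,5-bis(3-methylbut-2-enyl)benzoyl]phenyl methanesulfonate | CS(=O)(=O)Oc1cccc(C(=O)c2c(O)c(CC=C(C)C)c(O)c(CC=C(C)C)c2O)c1 | intermediate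
8 | geranyl bromide | CC(C)=CCC/C(C)=C/CBr | starting material
9 | racemic C5-geranyl-C5-prenyl dienone, aroyl phenol as mesylate | CC(C)=CCC/C(C)=C/CC1(CC=C(C)C)C(=O)C(CC=C(C)C)=C(O)C(C(=O)c2cccc(OS(C)(=O)=O)c2)=C1O | intermediate
10 | (6S)-enantiomer of 9 | CC(C)=CCC/C(C)=C/C[C@]1(CC=C(C)C)C(=O)C(CC=C(C)C)=C(O)C(C(=O)c2cccc(OS(C)(=O)=O)c2)=C1O | intermediate
11 | (6S)-6-geranyl-3,5-dihydroxy-4-(3-hydroxybenzoyl)-2,6-diprenylcyclohexa-2,4-dien-1-one | CC(C)=CCC/C(C)=C/C[C@]1(CC=C(C)C)C(=O)C(CC=C(C)C)=C(O)C(C(=O)c2cccc(O)c2)=C1O | intermediate
12 | dimethylallyl diphosphate | CC(C)=CCOP(=O)(O)OP(=O)(O)O | starting material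
13 | CNP0406274.2, (1S,5S,7R,8S) | CC(C)=CCC[C@@]1(C)[C@H](CC=C(C)C)C[C@]2(CC=C(C)C)C(=O)[C@@]1(CC=C(C)C)C(=O)C(C(=O)c1cccc(O)c1)=C2O | target

Total step count: 7. Longest linear sequence: 7 steps (1 → 2 → 5 → 7 → 9 → 10 → 11 → 13).

Steps most likely to fail

1. Step 7.
- What may go wrong: the enzyme may bind the substrate unproductively, close the cation onto C3 or an enol oxygen, prenylate the C5-prenyl alkene instead of C7=C8, or turn over too slowly for preparative work.
- Fallback: it uses known reaction types only, sets out from 7 and 6, and comes back at 13. The C7–prenyl bond is made first by auxiliary-controlled enolate alkylation. The same C8–C1 bond then closes ring B in a proton-initiated cationic cyclisation.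
- Commercial (E)-geranic acid is coupled through its pivaloyl mixed anhydride with (S)-4-benzyl-1,3-oxazolidin-2-one (lithiated with n-BuLi) to give the N-geranoyl imide F1.
- NaN(SiMe3)2 (THF, −78 °C) removes a proton of the C3 methyl group, which lies cis to the carbonyl. Compound 6 then alkylates the dienolate at the α-carbon from the face away from the benzyl group (deconjugative Evans alkylation), giving the α-prenyl β-methylidene imide F2.
- LiBH4 gives the primary alcohol F3. Tf2O/2,6-lutidine (CH2Cl2, −78 °C) gives the triflate F4, which is used at once.
- The dilithium salt of 7 (LiN(SiMe3)2, THF) is alkylated by F4 as in step 4. The two C5 epimers are now diastereomers and are parted on silica gel, the (5S,7R) isomer being the lavandulyl-type dienone F5, so no chiral chromatography is needed.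
- Formic acid protonates the 1,1-disubstituted alkene of F5. The tertiary C8 cation is captured by C1 through the chair that keeps the C7 prenyl group and the longer C8 chain equatorial, giving the target mesylate F6. Facial selectivity at the free C8 cation is the weak point of this path, and a C8 epimer would be removed by chromatography.
- NaOH in aqueous THF, as in step 6, then gives 13.

2. Step 4.
- What may go wrong: O-geranylation and repeated alkylation may outrun C-alkylation at the crowded prenyl-bearing carbon.
- Fallback: it sets out from 7 and comes back at 9, and the SN2 alkylation is replaced by a Tsuji–Trost reaction. Geraniol and methyl chloroformate/pyridine give geranyl methyl carbonate F7. Compound 7 is then treated with F7 and Pd(PPh3)4 (zerovalent palladium) in THF at rt.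
- O-allylation is reversible under these conditions, so material drains to the C-allylated dienone. Attack at the less substituted end of the π-geranyl complex gives the linear E product. The aryl mesylate does not add oxidatively with this catalyst at rt.

3. Step 5.
- What may go wrong: the antipodes may separate poorly, because the enol tautomers tail on the column and the geranyl and prenyl groups on C5 are much alike.
- Fallback: it sets out from 7, bypasses 9 and comes back at 10, and C5 is created enantioselectively instead of being resolved. Geraniol and Boc2O give geranyl tert-butyl carbonate F8.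
- Compound 7 is allylated with F8 under Pd2(dba)3·CHCl3 and a C2-symmetric trans-1,2-diaminocyclohexane bis(2-diphenylphosphinobenzamide) ligand (asymmetric Tsuji–Trost dearomatisation, linear-selective geranylation at a prochiral carbon nucleophile). The ligand antipode that gives the (S) product is chosen by experiment.

Further compounds
F1 | step 7 | (4S)-4-benzyl-3-[(2E)-3,7-dimethylocta-2,6-dienoyl]-1,3-oxazolidin-2-one | CC(C)=CCC/C(C)=C/C(=O)N1[C@@H](Cc2ccccc2)COC1=O
F2 | step 7 | (4S)-4-benzyl-3-[(2S)-7-methyl-3-methylidene-2-(3-methylbut-2-enyl)oct-6-enoyl]-1,3-oxazolidin-2-one | CC(C)=CCCC(=C)[C@H](CC=C(C)C)C(=O)N1[C@@H](Cc2ccccc2)COC1=O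
F3 | step 7 | (2S)-7-methyl-3-methylidene-2-(3-methylbut-2-enyl)oct-6-en-1-ol | CC(C)=CCCC(=C)[C@H](CC=C(C)C)CO
F4 | step 7 | (2S)-7-methyl-3-methylidene-2-(3-methylbut-2-enyl)oct-6-enyl trifluoromethanesulfonate | CC(C)=CCCC(=C)[C@H](CC=C(C)C)COS(=O)(=O)C(F)(F)F
F5 | step 7 | (6S)-3,5-dihydroxy-6-[(2R)-7-methyl-3-methylidene-2-(3-methylbut-2-enyl)oct-6-enyl]-4-[3-(methylsulfonyloxy)benzoyl]-2,6-bis(3-methylbut-2-enyl)cyclohexa-2,4-dien-1-one | CC(C)=CCCC(=C)[C@H](CC=C(C)C)C[C@]1(CC=C(C)C)C(=O)C(CC=C(C)C)=C(O)C(C(=O)c2cccc(OS(C)(=O)=O)c2)=C1O
F6 | step 7 | (1S,5S,7R,8S)-target with the aroyl phenol as methanesulfonate | CC(C)=CCC[C@@]1(C)[C@H](CC=C(C)C)C[C@]2(CC=C(C)C)C(=O)[C@@]1(CC=C(C)C)C(=O)C(C(=O)c1cccc(OS(C)(=O)=O)c1)=C2O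
F7 | step 4 | geranyl methyl carbonate | CC(C)=CCC/C(C)=C/COC(=O)OC
F8 | step 5 | geranyl tert-butyl carbonate | CC(C)=CCC/C(C)=C/COC(=O)OC(C)(C)C
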